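The ester C–O bond between the C3 hydroxymethyl oxygen of the isochromanone lactol and the 2,4-dihydroxy-5,6-dimethylbenzoate is the disconnection, and that benzene ring is not brought in ready-made. Its alternating pattern (ester carbon on C1′, hydroxyls on C2′ and C4′, methyls on C5′ and C6′) is a folded 3,5,7-triketo ester. Heating a diketo-dioxinone with the unprotected lactol diol releases an acylketene that acylates the only unhindered hydroxyl, C3–CH2OH; acetate then closes the C1′–C6′ bond by aldol condensation and the ring aromatises in the same flask. The precursor, (3R,4S)-3,8-dihydroxy-3-(hydroxymethyl)-6-methoxy-4,5-dimethylisochroman-1-one, comes from an enantioenriched indanone by ketol cleavage.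

Key step: step 13

Remark: C3 is a hemiketal carbon and is assumed to settle by ring–chain tautomerism on the (3R) anomer of the target (hydroxyl axial and anti to the C4 methyl, which the peri C5 methyl holds pseudo-axial); only C4 is installed by asymmetric synthesis, and C2 of indanones 11 and 12 is carried as an epimer mixture because it ends as that hemiketal carbon.

Step 1
Reactants: 1 1-bromo-3,5-dimethoxybenzene
Product: 2 2-bromo-4,6-dimethoxybenzaldehyde
Conditions: POCl3, DMF, 0 → 90 °C; then H2O
Reagents that add atoms: N,N-dimethylformamide (CN(C)C=O); water (O)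
Why: Vilsmeier–Haack formylation, in which the chloroiminium ion attacks C2 (para to one methoxy, ortho to the other) in preference to the carbon flanked by both methoxy groups, while the bromide is kept as the handle for step 3.

Step 2
Reactants: 2 2-bromo-4,6-dimethoxybenzaldehyde
Product: 3 1-bromo-3,5-dimethoxy-2-methylbenzene
Conditions: Et3SiH (2.5 equiv), TFA, CH2Cl2, 0 °C → rt
Reagents that add atoms: none
Why: Ionic hydrogenation of an electron-rich benzaldehyde proceeds through the methoxy-stabilised benzylic cation to the methyl group and leaves the aryl bromide untouched, with excess silane suppressing diarylmethane formation.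

Step 3
Reactants: 3 1-bromo-3,5-dimethoxy-2-methylbenzene
Product: 4 (3,5-dimethoxy-2-methylphenyl)boronic acid
Conditions: n-BuLi, THF, −78 °C; B(Oi-Pr)3, −78 °C → rt; 1 M HCl
Reagents that add atoms: triisopropyl borate (CC(C)OB(OC(C)C)OC(C)C); water (O)
Why: Bromine–lithium exchange at −78 °C is faster than any deprotonation, and the aryllithium is trapped by the borate and hydrolysed to the boronic acid (lithiation–borylation).

Step 4
Reactants: 4 (3,5-dimethoxy-2-methylphenyl)boronic acid; 5 isopropyl (2E)-but-2-enoate
Product: 7 (3R)-3-(3,5-dimethoxy-2-methylphenyl)butanoic acid, via isopropyl ester 6 (not isolated)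
Conditions: [Rh(acac)(C2H4)2] (3 mol %), (S)-BINAP (3.3 mol %), 1,4-dioxane/H2O 10:1, 100 °C; then LiOH, MeOH/H2O, 60 °C; then 1 M HCl
Reagents that add atoms: lithium hydroxide ([Li+].[OH-])
Why: Hayashi–Miyaura rhodium-catalysed asymmetric 1,4-addition of an arylboronic acid to an (E)-enoate should set C3 (the future C4 of the lactol) as R by aryl transfer to the α-si-bound enoate on the (S)-BINAP complex (the antipodal ligand is the remedy should the sense prove reversed), and the saponification in the same pot cannot touch this β-stereocentre.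

Step 5
Reactants: 7 (3R)-3-(3,5-dimethoxy-2-methylphenyl)butanoic acid
Product: 8 (3R)-5,7-dimethoxy-3,4-dimethyl-2,3-dihydro-1H-inden-1-one
Conditions: TFAA, TFA, CH2Cl2, 0 °C → rt
Reagents that add atoms: none
Why: Intramolecular Friedel–Crafts acylation through the mixed trifluoroacetic anhydride closes the five-membered ketone at the only ortho carbon that carries hydrogen (para to a methoxy group), so the future lactone carbonyl C1 is placed regiospecifically and the β-stereocentre is not involved.

Step 6
Reactants: 8 (3R)-5,7-dimethoxy-3,4-dimethyl-2,3-dihydro-1H-inden-1-one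
Product: 9 (3R)-7-hydroxy-5-methoxy-3,4-dimethyl-2,3-dihydro-1H-inden-1-one
Conditions: BCl3, CH2Cl2, −78 → 0 °C; then H2O
Reagents that add atoms: none
Why: Chelation-controlled ether cleavage, in which BCl3 bound to the C1 carbonyl removes only the peri C7 methyl group while the C5 methoxy para to the carbonyl is inert at this temperature.

Step 7
Reactants: 9 (3R)-7-hydroxy-5-methoxy-3,4-dimethyl-2,3-dihydro-1H-inden-1-one
Product: 11 (2RS,3R)-7-[(benzyloxy)methoxy]-2-[(benzyloxy)methyl]-5-methoxy-3,4-dimethyl-2,3-dihydro-1H-inden-1-one, via O-BOM ether 10 (not isolated)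
Conditions: NaH, BOMCl, THF, 0 °C → rt; then LiHMDS, −78 °C; BOMCl, −78 → −20 °C
Reagents that add atoms: benzyl chloromethyl ether (ClCOCc1ccccc1)
Why: Williamson O-alkylation of the phenoxide followed by C-alkylation of the kinetic lithium enolate with the same reactive chloromethyl ether installs the phenol protecting group and the future C3 hydroxymethyl carbon in one flask, the configuration at C2 being irrelevant.

Step 8
Reactants: 11 (2RS,3R)-7-[(benzyloxy)methoxy]-2-[(benzyloxy)methyl]-5-methoxy-3,4-dimethyl-2,3-dihydro-1H-inden-1-one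
Product: 12 (2RS,3S)-7-[(benzyloxy)methoxy]-2-[(benzyloxy)methyl]-2-hydroxy-5-methoxy-3,4-dimethyl-2,3-dihydro-1H-inden-1-one
Conditions: KHMDS, THF, −78 °C; 2-(phenylsulfonyl)-3-phenyloxaziridine, −78 °C; aq. NH4Cl
Reagents that add atoms: 2-(phenylsulfonyl)-3-phenyloxaziridine (O=S(=O)(N1OC1c1ccccc1)c1ccccc1)
Why: Davis α-hydroxylation of the tetrasubstituted potassium enolate gives the tertiary α-ketol at the only enolisable position, the low temperature preventing β-elimination of benzyloxide, and C3 is untouched (its descriptor becomes S only because C2 gains priority).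

Step 9
Reactants: 12 (2RS,3S)-7-[(benzyloxy)methoxy]-2-[(benzyloxy)methyl]-2-hydroxy-5-methoxy-3,4-dimethyl-2,3-dihydro-1H-inden-1-one
Product: 14 (3R,4S)-8-[(benzyloxy)methoxy]-3-[(benzyloxy)methyl]-3-hydroxy-6-methoxy-4,5-dimethyl-3,4-dihydro-1H-isochromen-1-one, via keto acid 13 (not isolated)
Conditions: NaIO4, THF/H2O 2:1, rt
Reagents that add atoms: sodium periodate ([Na+].[O-]I(=O)(=O)=O)
Why: Periodate cleavage of the α-ketol breaks C1–C2, turning C1 into the carboxylic acid and C2 into the ketone under near-neutral conditions that do not enolise the new α-aryl ketone, and the keto acid closes to the lactol whose C3 should settle as the anomerically favoured (3R) hemiketal with the hydroxyl anti to the C4 methyl.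

Step 10
Reactants: 14 (3R,4S)-8-[(benzyloxy)methoxy]-3-[(benzyloxy)methyl]-3-hydroxy-6-methoxy-4,5-dimethyl-3,4-dihydro-1H-isochromen-1-one
Product: 15 (3R,4S)-3,8-dihydroxy-3-(hydroxymethyl)-6-methoxy-4,5-dimethyl-3,4-dihydro-1H-isochromen-1-one
Conditions: H2 (1 atm), 10% Pd/C, EtOAc, rt
Reagents that add atoms: none
Why: Neutral hydrogenolysis cleaves both benzyl C–O bonds, the phenolic hemiformal collapsing to the phenol and formaldehyde, so the lactol with its epimerisable C4 is unveiled without any acid or base.

Step 11
Reactants: 16 2,2,6-trimethyl-4H-1,3-dioxin-4-one; 17 propanoyl chloride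
Product: 18 2,2-dimethyl-6-(2-oxobutyl)-4H-1,3-dioxin-4-one
Conditions: LiHMDS, THF, −78 °C; 17 (0.5 equiv), −78 °C; 1 M HCl
Reagents that add atoms: none
Why: γ-Acylation (vinylogous Claisen condensation) of the lithium dienolate of the dioxinone with the acid chloride gives the keto-dioxinone, the dienolate being kept in excess because the product is the stronger acid.

Step 12
Reactants: 18 2,2-dimethyl-6-(2-oxobutyl)-4H-1,3-dioxin-4-one; 19 N-acetylimidazole
Product: 20 2,2-dimethyl-6-(3-methyl-2,4-dioxopentyl)-4H-1,3-dioxin-4-one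
Conditions: LDA (2.1 equiv), THF, −78 °C; 19 (0.5 equiv), −78 → −40 °C; 1 M HCl
Reagents that add atoms: none
Why: Weiler-type dianion chemistry, in which the second deprotonation occurs at the α′ carbon of the ethyl ketone and this more nucleophilic site is C-acylated by the acylimidazole (Claisen condensation), the dianion being in excess to absorb the acidic product.

Step 13
Reactants: 15 (3R,4S)-3,8-dihydroxy-3-(hydroxymethyl)-6-methoxy-4,5-dimethyl-3,4-dihydro-1H-isochromen-1-one; 20 2,2-dimethyl-6-(3-methyl-2,4-dioxopentyl)-4H-1,3-dioxin-4-one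
Product: 24 [(3R,4S)-3,8-dihydroxy-6-methoxy-4,5-dimethyl-1-oxo-3,4-dihydro-1H-isochromen-3-yl]methyl 2,4-dihydroxy-5,6-dimethylbenzoate (target), via acylketene 21 (not isolated), via triketo ester 22 (not isolated), via aldol adduct 23 (not isolated)
Conditions: PhMe/1,4-dioxane 4:1, 105 °C, 20 (1.3 equiv) in portions; then CsOAc, i-PrOH/CH2Cl2, rt; then AcOH, 40 °C
Reagents that add atoms: none
Why: Thermal retro-[4+2] of 20 expels acetone and gives acylketene 21, to which the primary C3–CH2OH of 15 adds through a six-membered pseudopericyclic transition state, so the ester C–O bond is made without activating a di-ortho-substituted benzoic acid; the closest known reaction type is acylketene capture by alcohols from diketo-dioxinones followed by aromatisation of the triketo ester to a resorcylate. Acetate then enolises 22 and the ester α-carbon (future C1′) attacks the terminal methyl ketone (future C6′) in a 6-(enolendo)-exo-trig aldol to give 23, which loses water and enolises its two remaining ring ketones to the benzene ring on warming with acetic acid. No stereocentre is formed; C4 should keep its configuration because the lactol meets nothing more basic than acetate, and C3 remains the anomerically favoured hemiketal. The step needs chemoselective O-acylation: the primary hydroxyl is the only unhindered one, the tertiary hemiketal hydroxyl being flanked by four substituents and deactivated by the geminal acyloxy oxygen and the C8 phenol being tied up in a hydrogen bond to C1=O, and portionwise dosing of 20 keeps the ketene concentration low. It also needs C- over O-cyclisation of 22, which the weakly basic medium secures because pyranone formation is the acid-promoted pathway, while Claisen closure from the methyl-bearing carbon would give a quaternary ring that cannot aromatise and is reversible.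

Compound list
1 | 1-bromo-3,5-dimethoxybenzene | COc1cc(Br)cc(OC)c1 | starting material
2 | 2-bromo-4,6-dimethoxybenzaldehyde | COc1cc(Br)c(C=O)c(OC)c1 | intermediate
3 | 1-bromo-3,5-dimethoxy-2-methylbenzene | COc1cc(Br)c(C)c(OC)c1 | intermediate
4 | (3,5-dimethoxy-2-methylphenyl)boronic acid | COc1cc(B(O)O)c(C)c(OC)c1 | intermediate
5 | isopropyl (2E)-but-2-enoate | C/C=C/C(=O)OC(C)C | starting material
6 | isopropyl (3R)-3-(3,5-dimethoxy-2-methylphenyl)butanoate | COc1cc(OC)c(C)c(c1)[C@H](C)CC(=O)OC(C)C | intermediate (not isolated)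
7 | (3R)-3-(3,5-dimethoxy-2-methylphenyl)butanoic acid | COc1cc(OC)c(C)c(c1)[C@H](C)CC(=O)O | intermediate
8 | (3R)-5,7-dimethoxy-3,4-dimethyl-2,3-dihydro-1H-inden-1-one | COc1cc(OC)c2c(c1C)[C@H](C)CC2=O | intermediate
9 | (3R)-7-hydroxy-5-methoxy-3,4-dimethyl-2,3-dihydro-1H-inden-1-one | COc1cc(O)c2c(c1C)[C@H](C)CC2=O | intermediate
10 | (3R)-7-[(benzyloxy)methoxy]-5-methoxy-3,4-dimethyl-2,3-dihydro-1H-inden-1-one | COc1cc(OCOCc3ccccc3)c2c(c1C)[C@H](C)CC2=O | intermediate (not isolated)
11 | (2RS,3R)-7-[(benzyloxy)methoxy]-2-[(benzyloxy)methyl]-5-methoxy-3,4-dimethyl-2,3-dihydro-1H-inden-1-one | COc1cc(OCOCc3ccccc3)c2c(c1C)[C@H](C)C(COCc4ccccc4)C2=O | intermediate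
12 | (2RS,3S)-7-[(benzyloxy)methoxy]-2-[(benzyloxy)methyl]-2-hydroxy-5-methoxy-3,4-dimethyl-2,3-dihydro-1H-inden-1-one | COc1cc(OCOCc3ccccc3)c2c(c1C)[C@H](C)C(O)(COCc4ccccc4)C2=O | intermediate
13 | 2-[(benzyloxy)methoxy]-6-[(2S)-4-(benzyloxy)-3-oxobutan-2-yl]-4-methoxy-5-methylbenzoic acid | COc1cc(OCOCc3ccccc3)c(C(=O)O)c(c1C)[C@H](C)C(=O)COCc4ccccc4 | intermediate (not isolated)
14 | (3R,4S)-8-[(benzyloxy)methoxy]-3-[(benzyloxy)methyl]-3-hydroxy-6-methoxy-4,5-dimethyl-3,4-dihydro-1H-isochromen-1-one | COc1cc(OCOCc3ccccc3)c2c(c1C)[C@H](C)[C@](O)(COCc4ccccc4)OC2=O | intermediate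
15 | (3R,4S)-3,8-dihydroxy-3-(hydroxymethyl)-6-methoxy-4,5-dimethyl-3,4-dihydro-1H-isochromen-1-one | COc1cc(O)c2c(c1C)[C@H](C)[C@](O)(CO)OC2=O | intermediate
16 | 2,2,6-trimethyl-4H-1,3-dioxin-4-one | CC1=CC(=O)OC(C)(C)O1 | starting material
17 | propanoyl chloride | CCC(=O)Cl | starting material
18 | 2,2-dimethyl-6-(2-oxobutyl)-4H-1,3-dioxin-4-one | CCC(=O)CC1=CC(=O)OC(C)(C)O1 | intermediate
19 | N-acetylimidazole | CC(=O)n1ccnc1 | starting material
20 | 2,2-dimethyl-6-(3-methyl-2,4-dioxopentyl)-4H-1,3-dioxin-4-one (racemic at the methine) | CC(=O)C(C)C(=O)CC1=CC(=O)OC(C)(C)O1 | intermediate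
21 | 6-methyl-3,5,7-trioxooct-1-en-1-one (acylketene) | CC(=O)C(C)C(=O)CC(=O)C=C=O | intermediate (not isolated)
22 | [(3R,4S)-3,8-dihydroxy-6-methoxy-4,5-dimethyl-1-oxo-3,4-dihydro-1H-isochromen-3-yl]methyl 6-methyl-3,5,7-trioxooctanoate | COc1cc(O)c2c(c1C)[C@H](C)[C@](O)(COC(=O)CC(=O)CC(=O)C(C)C(C)=O)OC2=O | intermediate (not isolated)
23 | [(3R,4S)-3,8-dihydroxy-6-methoxy-4,5-dimethyl-1-oxo-3,4-dihydro-1H-isochromen-3-yl]methyl 2-hydroxy-2,3-dimethyl-4,6-dioxocyclohexane-1-carboxylate | COc1cc(O)c2c(c1C)[C@H](C)[C@](O)(COC(=O)C3C(=O)CC(=O)C(C)C3(C)O)OC2=O | intermediate (not isolated)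
24 | [(3R,4S)-3,8-dihydroxy-6-methoxy-4,5-dimethyl-1-oxo-3,4-dihydro-1H-isochromen-3-yl]methyl 2,4-dihydroxy-5,6-dimethylbenzoate | COc1cc(O)c2c(c1C)[C@H](C)[C@](O)(COC(=O)c1c(O)cc(O)c(C)c1C)OC2=O | target

Total step count: 13. Longest linear sequence: 11 steps (steps 1–10, then step 13); the dioxinone branch is steps 11–12.

Steps most likely to fail

Step 13. The acylketene may be consumed by its own enol oxygen (pyranone formation) or add to the hemiketal or phenolic oxygen before the neopentyl-like primary hydroxyl captures it, and the lactol may open during aromatisation so that C4 epimerises. The fallback sets out from 20 and 15 and returns at 24. Compound 20 alone is aromatised with Et3N in CH2Cl2, the dioxinone C5 serving as the aldol donor, to 7-hydroxy-2,2,5,6-tetramethyl-4H-1,3-benzodioxin-4-one F1, so that the 5-methylorsellinate ring is built first. Irradiation of F1 at about 300 nm in CH2Cl2 in the presence of 15 then expels acetone, and the quinoketene so formed is captured by the primary hydroxyl at room temperature without acid or base, giving 24 directly.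

Step 4. Protodeboronation of the electron-rich, ortho-substituted boronic acid may outrun transmetalation, and enantioface discrimination may be incomplete at 100 °C. The fallback sets out from 3 and returns at 7. (S)-4-Phenyloxazolidin-2-one is N-acylated with (E)-but-2-enoyl chloride (n-BuLi, THF, −78 °C) to (4S)-3-[(2E)-but-2-enoyl]-4-phenyl-1,3-oxazolidin-2-one F2. The Grignard reagent from 3 (Mg, THF) is added with CuBr·SMe2 at −20 °C, the aryl group entering the chelated s-cis imide on the face away from the C4 phenyl, to give (4S)-3-[(3R)-3-(3,5-dimethoxy-2-methylphenyl)butanoyl]-4-phenyl-1,3-oxazolidin-2-one F3, which can be purified as a single diastereomer. LiOH/H2O2 in THF/H2O then releases acid 7 and the auxiliary.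

Step 7. The hard chloromethyl ether may O-alkylate the ketone enolate, a second alkylation may occur at C2, or O-alkylation of the chelated phenoxide may stall. The fallback sets out from 9 and returns at 11. Compound 9 is converted with LiHMDS/TMSCl at −78 °C into {[(1R)-6-methoxy-1,7-dimethyl-3-(trimethylsilyloxy)-1H-inden-4-yl]oxy}(trimethyl)silane F4. ZnBr2-catalysed reaction of this enol silane with BOMCl in CH2Cl2 at 0 °C (oxocarbenium alkylation, possible only at carbon) and aqueous work-up, which also removes the aryl silyl ether, give (2RS,3R)-2-[(benzyloxy)methyl]-7-hydroxy-5-methoxy-3,4-dimethyl-2,3-dihydro-1H-inden-1-one F5. O-Alkylation of the phenol with BOMCl and i-Pr2NEt then gives 11.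

Further compounds
F1 | step 13 | 7-hydroxy-2,2,5,6-tetramethyl-4H-1,3-benzodioxin-4-one | CC1(C)OC(=O)c2c(C)c(C)c(O)cc2O1
F2 | step 4 | (4S)-3-[(2E)-but-2-enoyl]-4-phenyl-1,3-oxazolidin-2-one | C/C=C/C(=O)N1C(=O)OC[C@@H]1c1ccccc1
F3 | step 4 | (4S)-3-[(3R)-3-(3,5-dimethoxy-2-methylphenyl)butanoyl]-4-phenyl-1,3-oxazolidin-2-one | COc1cc(OC)c(C)c(c1)[C@H](C)CC(=O)N2C(=O)OC[C@@H]2c3ccccc3
F4 | step 7 | {[(1R)-6-methoxy-1,7-dimethyl-3-(trimethylsilyloxy)-1H-inden-4-yl]oxy}(trimethyl)silane | COc1cc(O[Si](C)(C)C)c2c(c1C)[C@H](C)C=C2O[Si](C)(C)C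
F5 | step 7 | (2RS,3R)-2-[(benzyloxy)methyl]-7-hydroxy-5-methoxy-3,4-dimethyl-2,3-dihydro-1H-inden-1-one | COc1cc(O)c2c(c1C)[C@H](C)C(COCc3ccccc3)C2=O
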